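**Retrosynthetic overview**
1. Target 25 ⇐ C3 angeloylation of tetraol 22 (three primary OH masked as silyl ethers) ⇐ hydride reduction of a butenolide and two ester protecting groups; C8=CH2 ⇐ C8 ketone (Takai–Lombardo).
2. Side chain C11–C16 ⇐ vinylogous (1,6) Michael addition of the C9 β-keto ester 16 to 4-vinylfuran-2(5H)-one, then loss of the ester.
3. Ring B ⇐ one-flask [3+3] annulation of ring-A allylic alcohol 11 (C10=C5–C6–OH) with the bis-silyl dienol ether of methyl acetoacetate (C7–C8–C9): C6–C7 by SN1 γ-alkylation, C9–C10 by cation–olefin cyclization.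
4. Enabling feature: in ring B the sp2 carbon C8 sits between C7 and C9, so C7–C8–C9 is an acetone 1,3-dianion unit; C6–C5–C10 of ring A is an allyl unit whose tertiary end C10 is the quaternary centre and whose middle carbon C5 carries only H.
5. Ring A is made first, from (R)-carvone (C6 dialkylation sets C4, the isopropenyl group becomes the C3 oxygen, the enone carbonyl becomes C5); ring B is closed second.

Key step: step 7

Remark: the SMILES is taken as drawn, i.e. (3R,4S,5S,9R,10S) with the C3 oxygen and the C4 CH2OH group trans-diequatorial, the C4 and C10 methyl groups axial and cis, a (Z)-2-methylbut-2-enoate (angelate) at C3 and the two side-chain CH2OH groups cis on C13=C14; labdane numbering is used (C1–C10 decalin, C11–C16 side chain, C17 exocyclic methylene, C18 methyl and C19 CH2OH on C4, C20 methyl on C10).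

**Step 1**
Reactants: 1 (R)-(−)-carvone
Product: 3 (5R,6S)-6-methylcarvone (trans; the minor cis epimer is carried along), via lithium dienolate 2 (not isolated)
Conditions: LiN(i-Pr)2 (1.1 equiv), THF, −78 °C; MeI, −78 → 0 °C
Reagents that add atoms: iodomethane (CI)
Why: Kinetic α′-deprotonation and SN2 methylation of the cross-conjugated lithium dienolate (enolate alkylation); the new C6 centre should form mainly trans to the isopropenyl group, but it is planarised again in step 2, so both epimers serve.

**Step 2**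
Reactants: 3 (5R,6S)-6-methylcarvone
Product: 6 (5S,6R)-2,6-dimethyl-6-[(pivaloyloxy)methyl]-5-(prop-1-en-2-yl)cyclohex-2-en-1-one, via lithium enolate 4 (not isolated), via lithium aldolate 5 (not isolated)
Conditions: LiN(i-Pr)2 (1.2 equiv), THF, −78 °C; CH2O (gas, cracked from paraformaldehyde), −78 °C; t-BuCOCl, −78 → 0 °C
Reagents that add atoms: formaldehyde (C=O); pivaloyl chloride (CC(C)(C)C(Cl)=O)
Why: Aldol addition of the tetrasubstituted enolate to formaldehyde should occur anti to the neighbouring isopropenyl group, so the quaternary carbon (future C4) carries CH2O trans and CH3 cis to it, and acylation of the aldolate in the same flask blocks the retro-aldol path.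

**Step 3**
Reactants: 6 (5S,6R)-2,6-dimethyl-6-[(pivaloyloxy)methyl]-5-(prop-1-en-2-yl)cyclohex-2-en-1-one
Product: 8 (5R,6S)-5-acetoxy-2,6-dimethyl-6-[(pivaloyloxy)methyl]cyclohex-2-en-1-one, via methoxy hydroperoxide 7 (not isolated)
Conditions: O3, CH2Cl2/MeOH 5:1, −78 °C (Sudan Red 7B end point); Ac2O, Et3N, DMAP (cat.), −78 → 23 °C
Reagents that add atoms: ozone (O=[O+][O-]); methanol (CO)
Why: Ozone should cleave the electron-rich 1,1-disubstituted alkene in preference to the enone, methanol traps the carbonyl oxide, and acetylation triggers a Criegee rearrangement in which the ring carbon migrates to oxygen with retention, so the isopropenyl group becomes the C3 acetate (its acetyl group is the old isopropenyl C–CH3 unit).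

**Step 4**
Reactants: 8 (5R,6S)-5-acetoxy-2,6-dimethyl-6-[(pivaloyloxy)methyl]cyclohex-2-en-1-one
Product: 10 (5R,6S)-5-acetoxy-2,6-dimethyl-6-[(pivaloyloxy)methyl]cyclohex-1-en-1-yl trifluoromethanesulfonate, via lithium enolate 9 (not isolated)
Conditions: LiBH(s-Bu)3 (1.05 equiv), THF, −78 °C; PhNTf2, −78 → 0 °C
Reagents that add atoms: N-phenylbis(trifluoromethanesulfonimide) (O=S(=O)(N(c1ccccc1)S(=O)(=O)C(F)(F)F)C(F)(F)F)
Why: Conjugate hydride reduction of the α-methyl enone gives the tetrasubstituted lithium enolate regiospecifically (the other α-carbon is quaternary), and O-sulfonylation fixes it as the enol triflate; no stereocentre is formed.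

**Step 5**
Reactants: 10 (5R,6S)-5-acetoxy-2,6-dimethyl-6-[(pivaloyloxy)methyl]cyclohex-1-en-1-yl trifluoromethanesulfonate
Product: 11 {(5R,6S)-5-acetoxy-2,6-dimethyl-6-[(pivaloyloxy)methyl]cyclohex-1-en-1-yl}methanol
Conditions: Bu3SnCH2OH (1.5 equiv), Pd(PPh3)4 (5 mol %), LiCl (3 equiv), dioxane, 100 °C
Reagents that add atoms: (tributylstannyl)methanol (OC[Sn](CCCC)(CCCC)CCCC)
Why: Stille cross-coupling of the enol triflate with the hydroxymethyl stannane should install the one-carbon allylic alcohol (future C6) on the tetrasubstituted alkene without touching the two esters.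

**Step 6**
Reactants: 12 methyl 3-(trimethylsilyloxy)but-2-enoate
Product: 14 1-methoxy-1,3-bis(trimethylsilyloxy)buta-1,3-diene, via lithium dienolate 13 (not isolated)
Conditions: LiN(i-Pr)2 (1.1 equiv), THF, −78 °C; Me3SiCl, −78 → 0 °C
Reagents that add atoms: chlorotrimethylsilane (C[Si](C)(C)Cl)
Why: γ-Deprotonation of the silyl enol ether of methyl acetoacetate and O-silylation of the ester dienolate give the 1,3-bis(silyloxy)diene, a masked acetoacetate γ,α-dianion.

**Step 7**
Reactants: 11 {(5R,6S)-5-acetoxy-2,6-dimethyl-6-[(pivaloyloxy)methyl]cyclohex-1-en-1-yl}methanol and 14 1-methoxy-1,3-bis(trimethylsilyloxy)buta-1,3-diene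
Product: 16 trans-fused bicyclic β-keto ester methyl 6-acetoxy-5,8a-dimethyl-2-oxo-5-[(pivaloyloxy)methyl]decahydronaphthalene-1-carboxylate (C9 ester equatorial), via monocyclic keto ester 15 (not isolated)
Conditions: 14 (1.5 equiv), SnCl4 (2.5 equiv), CH2Cl2, −78 → 0 °C
Reagents that add atoms: none
Why: Proposed new method: SnCl4 should ionise allylic alcohol 11 to the 2-methylcyclohexenylmethyl cation, which is captured at its primary terminus (C6) by the terminal carbon of diene 14 (C7); silanol-mediated desilylation then gives keto ester 15 as its tin chelate, and return of the proton to C5 of the tetrasubstituted C5=C10 alkene generates the tertiary C10 cation, which is trapped by the enol carbon between the two carbonyls (C9). The closest known reaction types are the Lewis acid γ-alkylation of 1,3-bis(silyloxy)dienes by SN1-active electrophiles and the SnCl4-promoted cation–olefin cyclization of unsaturated β-keto esters; running both in one flask, with the hydroxyl proton of 11 ending on C5 and both silyl groups leaving as hexamethyldisiloxane, is the new element. Ring B closes in a 6-(enolendo) mode onto the cyclohexyl cation through a chair transition state. C5 and C10 are controlled by the ring-A chair in which the C3 acetate and the C4 CH2OPiv group are equatorial and the C4 methyl is axial: H-5 should enter anti to that axial methyl and C9 should bond equatorially to C10, giving the trans-decalin with the C10 methyl axial, while C9 (epimerisable) settles with the ester equatorial. The step needs γ- over α-attack of the diene (secured by its terminal silyl enol ether carbon), attack at C6 rather than C10 of the allyl cation (primary against tertiary terminus) and C- over O-cyclization (favoured by the doubly activated C9 and SnCl4 chelation).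

**Step 8**
Reactants: 17 4-bromofuran-2(5H)-one
Product: 18 4-vinylfuran-2(5H)-one
Conditions: Bu3SnCH=CH2 (1.1 equiv), Pd(PPh3)2Cl2 (3 mol %), BHT (cat.), THF, 65 °C
Reagents that add atoms: tributyl(vinyl)stannane (C=C[Sn](CCCC)(CCCC)CCCC)
Why: Stille coupling of the β-bromo enoate (a vinylogous acyl bromide, fast oxidative addition) with the vinyl stannane.

**Step 9**
Reactants: 16 bicyclic β-keto ester and 18 4-vinylfuran-2(5H)-one
Product: 19 methyl 6-acetoxy-5,8a-dimethyl-2-oxo-1-[2-(5-oxo-2,5-dihydrofuran-3-yl)ethyl]-5-[(pivaloyloxy)methyl]decahydronaphthalene-1-carboxylate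
Conditions: DBU (0.3 equiv), MeCN, 0 → 40 °C
Reagents that add atoms: none
Why: Base-catalysed vinylogous (1,6) Michael addition of the β-keto ester enolate to the unsubstituted vinyl terminus of the dienoate (the 1,4-position is a fully substituted β-carbon), followed by γ-protonation to the conjugated butenolide; attack should come anti to the axial C10 methyl, but this C9 configuration is reset in step 10.

**Step 10**
Reactants: 19 Michael adduct
Product: 20 4-{2-[6-acetoxy-5,8a-dimethyl-2-oxo-5-(pivaloyloxymethyl)decahydronaphthalen-1-yl]ethyl}furan-2(5H)-one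
Conditions: LiCl (4 equiv), H2O (2 equiv), DMSO, 140 °C
Reagents that add atoms: none
Why: Krapcho dealkoxycarbonylation of the α,α-disubstituted β-keto ester; protonation of the resulting enolate and equilibration should place the C9 side chain equatorial, cis to the C10 methyl, as in the target.

**Step 11**
Reactants: 20 C8 ketone
Product: 21 4-{2-[6-acetoxy-5,8a-dimethyl-2-methylidene-5-(pivaloyloxymethyl)decahydronaphthalen-1-yl]ethyl}furan-2(5H)-one
Conditions: Zn, CH2Br2, TiCl4, THF/CH2Cl2, 0 → 23 °C
Reagents that add atoms: dibromomethane (BrCBr)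
Why: Takai–Lombardo methylenation with the non-basic CH2(ZnBr)2/TiCl4 reagent should convert the hindered, enolisable C8 ketone into the exocyclic methylene without epimerising C9 and without attacking the lactone or the esters.

**Step 12**
Reactants: 21 methylidene butenolide
Product: 22 (Z)-2-{2-[6-hydroxy-5-(hydroxymethyl)-5,8a-dimethyl-2-methylidenedecahydronaphthalen-1-yl]ethyl}but-2-ene-1,4-diol
Conditions: i-Bu2AlH (9 equiv), CH2Cl2, −78 → 0 °C; aq. KNaC4H4O6 (potassium sodium tartrate)
Reagents that add atoms: none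
Why: 1,2-Hydride reduction of the butenolide (lactone to lactol to diol) keeps the ring-enforced Z geometry of C13=C14, and the same reagent cleaves the acetate and the pivalate.

**Step 13**
Reactants: 22 tetraol
Product: 23 15,16,19-tris(tert-butyldimethylsilyl) ether of 22 (C3 hydroxyl free)
Conditions: t-BuMe2SiCl (3.3 equiv), imidazole, DMF, 0 °C
Reagents that add atoms: tert-butyl(chloro)dimethylsilane (CC(C)(C)[Si](C)(C)Cl)
Why: Silylation discriminates on steric grounds: the three primary hydroxyls should react, the secondary C3 hydroxyl next to quaternary C4 should not.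

**Step 14**
Reactants: 23 tris-silyl ether
Product: 24 3-O-angeloyl derivative of 23
Conditions: angelic acid (3 equiv), 2,4,6-Cl3C6H2COCl (3 equiv), Et3N, toluene, 23 °C; then 23, toluene, 80 °C (no DMAP)
Reagents that add atoms: angelic acid (C/C=C(/C)C(O)=O)
Why: Yamaguchi-type esterification through the mixed 2,4,6-trichlorobenzoic anhydride should acylate the remaining C3 hydroxyl, and leaving out nucleophilic catalysts avoids addition–elimination on the angeloyl unit and so keeps the Z geometry.

**Step 15**
Reactants: 24 angelate tris-silyl ether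
Product: 25 target (CNP0237954.1)
Conditions: HF·pyridine, pyridine, THF, 0 → 23 °C
Reagents that add atoms: none
Why: Fluoride cleavage of the three silyl ethers under buffered, weakly acidic conditions, which should suppress migration of the C3 angeloyl group to the neighbouring C19 hydroxyl.

**Compound list**
1 | (R)-(−)-carvone | CC1=CC[C@@H](C(C)=C)CC1=O | starting material
2 | lithium dienolate of carvone (O–Li on C1, C1=C6) | CC1=CC[C@@H](C(C)=C)C=C1O[Li] | intermediate
3 | (5R,6S)-6-methylcarvone, (5R,6S)-2,6-dimethyl-5-(prop-1-en-2-yl)cyclohex-2-en-1-one | CC1=CC[C@@H](C(C)=C)[C@H](C)C1=O | intermediate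
4 | lithium enolate of 3 (C1=C6 tetrasubstituted) | CC1=CC[C@@H](C(C)=C)C(C)=C1O[Li] | intermediate
5 | lithium aldolate, 6-(lithiooxymethyl)-6-methylcarvone, CH2O trans to isopropenyl | CC1=CC[C@@H](C(C)=C)[C@](C)(CO[Li])C1=O | intermediate
6 | (5S,6R)-2,6-dimethyl-6-[(pivaloyloxy)methyl]-5-(prop-1-en-2-yl)cyclohex-2-en-1-one | CC1=CC[C@@H](C(C)=C)[C@](C)(COC(=O)C(C)(C)C)C1=O | intermediate
7 | α-methoxy hydroperoxide from ozonolysis of 6 (epimers at the peroxy carbon) | CC1=CC[C@@H](C(C)(OC)OO)[C@](C)(COC(=O)C(C)(C)C)C1=O | intermediate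
8 | (5R,6S)-5-acetoxy-2,6-dimethyl-6-[(pivaloyloxy)methyl]cyclohex-2-en-1-one | CC1=CC[C@@H](OC(C)=O)[C@](C)(COC(=O)C(C)(C)C)C1=O | intermediate
9 | lithium enolate from conjugate reduction of 8 | [Li]OC1=C(C)CC[C@@H](OC(C)=O)[C@]1(C)COC(=O)C(C)(C)C | intermediate
10 | (5R,6S)-5-acetoxy-2,6-dimethyl-6-[(pivaloyloxy)methyl]cyclohex-1-en-1-yl trifluoromethanesulfonate | FC(F)(F)S(=O)(=O)OC1=C(C)CC[C@@H](OC(C)=O)[C@]1(C)COC(=O)C(C)(C)C | intermediate
11 | {(5R,6S)-5-acetoxy-2,6-dimethyl-6-[(pivaloyloxy)methyl]cyclohex-1-en-1-yl}methanol (ring A with C6–OH; labdane 3R,4S) | OCC1=C(C)CC[C@@H](OC(C)=O)[C@]1(C)COC(=O)C(C)(C)C | intermediate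
12 | methyl 3-(trimethylsilyloxy)but-2-enoate (E/Z mixture as sold; geometry immaterial) | COC(=O)C=C(C)O[Si](C)(C)C | starting material
13 | lithium dienolate of 12 | COC(O[Li])=CC(=C)O[Si](C)(C)C | intermediate
14 | 1-methoxy-1,3-bis(trimethylsilyloxy)buta-1,3-diene (ketene acetal geometry immaterial) | COC(O[Si](C)(C)C)=CC(=C)O[Si](C)(C)C | intermediate
15 | monocyclic keto ester, methyl 5-{(5R,6S)-5-acetoxy-2,6-dimethyl-6-[(pivaloyloxy)methyl]cyclohex-1-en-1-yl}-3-oxopentanoate | COC(=O)CC(=O)CCC1=C(C)CC[C@@H](OC(C)=O)[C@]1(C)COC(=O)C(C)(C)C | intermediate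
16 | methyl 6-acetoxy-5,8a-dimethyl-2-oxo-5-[(pivaloyloxy)methyl]decahydronaphthalene-1-carboxylate, trans-fused, C9 ester equatorial (labdane: 3-OAc, 19-OPiv, 8-oxo, C9–CO2Me) | O=C1CC[C@H]2[C@@](C)(CC[C@@H](OC(C)=O)[C@]2(C)COC(=O)C(C)(C)C)[C@@H]1C(=O)OC | intermediate
17 | 4-bromofuran-2(5H)-one | BrC1=CC(=O)OC1 | starting material
18 | 4-vinylfuran-2(5H)-one | C=CC1=CC(=O)OC1 | intermediate
19 | methyl 6-acetoxy-5,8a-dimethyl-2-oxo-1-[2-(5-oxo-2,5-dihydrofuran-3-yl)ethyl]-5-[(pivaloyloxy)methyl]decahydronaphthalene-1-carboxylate (side chain axial at C9) | O=C1CC[C@H]2[C@@](C)(CC[C@@H](OC(C)=O)[C@]2(C)COC(=O)C(C)(C)C)[C@]1(CCC3=CC(=O)OC3)C(=O)OC | intermediate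
20 | 4-{2-[6-acetoxy-5,8a-dimethyl-2-oxo-5-(pivaloyloxymethyl)decahydronaphthalen-1-yl]ethyl}furan-2(5H)-one (side chain equatorial at C9) | O=C1CC[C@H]2[C@@](C)(CC[C@@H](OC(C)=O)[C@]2(C)COC(=O)C(C)(C)C)[C@@H]1CCC3=CC(=O)OC3 | intermediate
21 | 4-{2-[6-acetoxy-5,8a-dimethyl-2-methylidene-5-(pivaloyloxymethyl)decahydronaphthalen-1-yl]ethyl}furan-2(5H)-one | C=C1CC[C@H]2[C@@](C)(CC[C@@H](OC(C)=O)[C@]2(C)COC(=O)C(C)(C)C)[C@@H]1CCC3=CC(=O)OC3 | intermediate
22 | tetraol, (Z)-2-{2-[6-hydroxy-5-(hydroxymethyl)-5,8a-dimethyl-2-methylidenedecahydronaphthalen-1-yl]ethyl}but-2-ene-1,4-diol | C=C1CC[C@H]2[C@@](C)(CC[C@@H](O)[C@]2(C)CO)[C@@H]1CC/C(=C/CO)CO | intermediate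
23 | 15,16,19-tris(tert-butyldimethylsilyl) ether of 22 | C=C1CC[C@H]2[C@@](C)(CC[C@@H](O)[C@]2(C)CO[Si](C)(C)C(C)(C)C)[C@@H]1CC/C(=C/CO[Si](C)(C)C(C)(C)C)CO[Si](C)(C)C(C)(C)C | intermediate
24 | 3-O-[(Z)-2-methylbut-2-enoyl] derivative of 23 | C=C1CC[C@H]2[C@@](C)(CC[C@@H](OC(=O)/C(C)=C\C)[C@]2(C)CO[Si](C)(C)C(C)(C)C)[C@@H]1CC/C(=C/CO[Si](C)(C)C(C)(C)C)CO[Si](C)(C)C(C)(C)C | intermediate
25 | target, (3R,4S,5S,9R,10S)-15,16,19-trihydroxylabda-8(17),13(Z)-dien-3-yl (Z)-2-methylbut-2-enoate | C=C1CC[C@H]2[C@@](C)(CC[C@@H](OC(=O)/C(C)=C\C)[C@]2(C)CO)[C@@H]1CC/C(=C/CO)CO | target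

**Step count and risks**
Total step count: 15. Longest linear sequence: 13 steps (steps 1–5, 7, 9–15).

Most likely to fail, 1: step 7 (Proposed new method). The dienol ether may be desilylated before it meets the cation (loss of γ-regiocontrol). The cation may eliminate to a diene instead of being captured. The keto oxygen may close onto C10 (O-cyclization to a dihydropyran). The proton may be delivered to the wrong face of C5. Fallback, known chemistry in two separate bond formations, setting out from 11 and coming back at 16: alcohol 11 is converted with CBr4 and PPh3 (CH2Cl2, 0 °C) into the allylic bromide F1. The dianion of methyl acetoacetate (NaH, then n-BuLi, THF, 0 °C) is alkylated by F1 at its terminal carbon, which gives keto ester 15, now isolated. Treatment of 15 with SnCl4 in CH2Cl2 at 0 °C (cation–olefin cyclization ended by the β-keto ester) should then give 16.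

Most likely to fail, 2: step 9. Conjugate addition at the hindered C9 may be slow, so that polymerization of the vinyl butenolide or retro-addition wins. Fallback, setting out from 16 and coming back at 20: keto ester 16 is added (K2CO3, acetone) to the simple enone CH2=CHC(=O)CH2OSiMe2t-Bu, an ordinary Michael acceptor, to give the diketo ester F2. Dealkoxycarbonylation (LiCl, wet DMSO, 140 °C) gives the diketone F3, and HF·pyridine frees the α-hydroxy ketone F4. Heating F4 with Ph3P=C=C=O in toluene (O-acylation by the ketene ylide, then intramolecular Wittig olefination of the neighbouring ketone) closes the butenolide and should give 20.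

Most likely to fail, 3: step 14. Acylation of the hindered C3 hydroxyl may stall, and forcing it may isomerise the Z-alkene of the angeloyl unit to the E (tiglate) form. Fallback, setting out from 23 and coming back at 24, building the Z-alkene after the ester bond is made: 23 is esterified with but-2-ynoic acid (DCC, DMAP, CH2Cl2) to the but-2-ynoate F5. Hydrostannation with Bu3SnH and Pd(PPh3)4 (syn addition, tin α to the carbonyl) gives the (E)-2-(tributylstannyl)but-2-enoate F6. Stille methylation (MeI, Pd2(dba)3, P(2-furyl)3, CuI, DMF) with retention of geometry should give 24.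

**Further compounds**
F1 | step 7 | {(1S,6R)-6-acetoxy-2-(bromomethyl)-1,3-dimethylcyclohex-2-en-1-yl}methyl pivalate (allylic bromide of 11) | BrCC1=C(C)CC[C@@H](OC(C)=O)[C@]1(C)COC(=O)C(C)(C)C
F2 | step 9 | Michael adduct of 16 with 1-(tert-butyldimethylsilyloxy)but-3-en-2-one (C9 carries CO2Me and CH2CH2C(=O)CH2OSi) | O=C1CC[C@H]2[C@@](C)(CC[C@@H](OC(C)=O)[C@]2(C)COC(=O)C(C)(C)C)[C@]1(CCC(=O)CO[Si](C)(C)C(C)(C)C)C(=O)OC
F3 | step 9 | dealkoxycarbonylated diketone (C9–H, side chain equatorial) | O=C1CC[C@H]2[C@@](C)(CC[C@@H](OC(C)=O)[C@]2(C)COC(=O)C(C)(C)C)[C@@H]1CCC(=O)CO[Si](C)(C)C(C)(C)C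
F4 | step 9 | α-hydroxy ketone | O=C1CC[C@H]2[C@@](C)(CC[C@@H](OC(C)=O)[C@]2(C)COC(=O)C(C)(C)C)[C@@H]1CCC(=O)CO
F5 | step 14 | 3-O-(but-2-ynoyl) derivative of 23 | C=C1CC[C@H]2[C@@](C)(CC[C@@H](OC(=O)C#CC)[C@]2(C)CO[Si](C)(C)C(C)(C)C)[C@@H]1CC/C(=C/CO[Si](C)(C)C(C)(C)C)CO[Si](C)(C)C(C)(C)C
F6 | step 14 | 3-O-[(E)-2-(tributylstannyl)but-2-enoyl] derivative of 23 | C=C1CC[C@H]2[C@@](C)(CC[C@@H](OC(=O)/C([Sn](CCCC)(CCCC)CCCC)=C\C)[C@]2(C)CO[Si](C)(C)C(C)(C)C)[C@@H]1CC/C(=C/CO[Si](C)(C)C(C)(C)C)CO[Si](C)(C)C(C)(C)C
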